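(Readings and results are calculated on assumed constants, and the scatter is random.)

The spring run reaches 18% of target by 12.0 min and the winter run 23%, and both curves bend with 83% and 76% of the substrate, the limiting reagent, still read.

| flask | substrate | partner | free catalyst | remark | time |
|---|---|---|---|---|---|
| spring | 0.30 M | 0.49 M | 60 mM | run made earlier |  |
| winter | 0.30 M | 0.66 M | 60 mM | run made earlier |  |
| teal | 0.30 M | 0.330 M | 60 mM |  | 1.0 h |
| amber | 0.080 M | 0.330 M | 60 mM |  | 0.30 h |

- spring (time / min: target / %, substrate / %): 2.00: 3, 98; 4.00: 7, 88; 6.00: 12, 91; 8.00: 16, 85; 10.0: 18, 84; 12.0: 18, 83
- winter (time / min: target / %, substrate / %): 2.00: 9, 96; 4.00: 12, 88; 6.00: 18, 85; 8.00: 22, 78; 10.0: 20, 78; 12.0: 23, 76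

(standard deviation of a reading: 2 percentage points)

- which of the two ends with the higher amount of target, in percent of the substrate charged ("neither" if they lie within 2 percentage points) (teal / amber / neither)
- target at the end, in percent of the substrate charged, teal
- target at the end, in percent of the substrate charged, amber

- the earlier runs were read with a standard deviation of 2 percentage points

I write the balance of substrate and assume that its loss is proportional to substrate, to partner and to whatever carries the reaction. Taking substrate left as charge less target, spring gives 0.405 L mol⁻¹ at 12.0 min and winter 0.396 L mol⁻¹, which agree despite their different partner charges. I keep their mean, 0.401 L mol⁻¹, as the dose: the log of substrate charged over substrate left, per partner charged.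

Now the ladder of times. On the shortest rung, the 12.0 min of readings, the mean dose is 0.171 L mol⁻¹ after 4.00 min, and the next 8.00 min add 0.230 L mol⁻¹, which is less per minute. At the early pace and teal's partner, substrate would need 70.9 min to fall by a factor of e, longer than the readings last. So I read the bend as a fading carrier, not as substrate running down. Amber's 0.30 h is the next rung, and teal's 1.0 h is the last, still short of that substrate time.

I guess at a slow tail, with the dose gaining equally for each equal factor of time, though the runs show one such factor and never vary substrate. That gives 0.485 L mol⁻¹ for amber and 0.737 L mol⁻¹ for teal. I hold partner at its charge, which is rough for teal, with less partner per substrate than amber, 1.10 against 4.12. On that assumption I reckon 14.8% for amber and 21.6% for teal, with teal ahead.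

The forecast answers neither, with 13% for teal and 14% for amber, “Treating the plateau as an equilibrium”. It parts from my reckoning on teal.

    substrate + partner + free catalyst → free catalyst + target (k = 49.0 L² mol⁻² h⁻¹)
    target + free catalyst ⇌ isomer of the product + free catalyst, rate k2*[free catalyst]*[target] forward; the back reaction follows from the equilibrium constant (K = 0.580, k = 4.50 L mol⁻¹ h⁻¹)
    2 free catalyst → spent catalyst (k = 16.0 L mol⁻¹ h⁻¹)

Teal ends at 33.0% and amber at 19.4%, so teal ends higher. At 1.00 h teal still holds 34.2% of its free catalyst, with 65.8% spent. Its 64% of substrate left gives a dose of 1.34 L mol⁻¹, up from 0.401 L mol⁻¹ at 12.0 min and above my 0.737 L mol⁻¹. A neighbour of teal with 1.3 M of partner also stands at 34.2% of free catalyst. Teal's dose times that partner leaves 17.5% of the substrate, and the neighbour holds 15.6%.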